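**Retrosynthetic overview**
1. The ester C–O bond is made last, on the only secondary hydroxyl of the silyl-protected dauc-7-ene triol 13.
2. The C4–OH and C3a–H come from syn hydroboration of a C3a=C4 alkene. The C7=C8 alkene comes from a C7 ketone through its enol triflate.
3. The seven-membered ring and the quaternary C8a are made in one flask from alkynediol 8: 5-exo-dig oxycyclisation to a 2-methylideneoxolane, then Claisen ring expansion (C8–C8a bond) to the cycloheptenone.
4. Alkynediol 8 comes from enal 4 by an aldol with a silyl ynone and a chelation-controlled methyl addition.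
5. Ring order: cyclopentene first (from (S)-terpinen-4-ol by ozonolysis and aldol condensation), then the oxolane (transient) and the seven-membered carbocycle together.

Assumption: (S)-(+)-terpinen-4-ol (1) is bought in ≥98% ee; it fixes the absolute configuration of the whole route.
Locants in the Why lines are the azulene locants of 16 (C3 = C(OH)iPr, C3a–H, C4 = ester carbon, C6 = C(OH)Me, C7=C8, C8a = C–Me). [Cp] = (5R)-2-methyl-5-(propan-2-yl)-5-[(triethylsilyl)oxy]cyclopent-1-en-1-yl.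

**Step 1**
Reactants: 1 (S)-(+)-terpinen-4-ol [(1S)-4-methyl-1-(propan-2-yl)cyclohex-3-en-1-ol]
Product: 2 triethyl{[(1S)-4-methyl-1-(propan-2-yl)cyclohex-3-en-1-yl]oxy}silane
Conditions: TESOTf, 2,6-lutidine, CH2Cl2, −78 → 0 °C
Reagents that add atoms: triethylsilyl trifluoromethanesulfonate CC[Si](CC)(CC)OS(=O)(=O)C(F)(F)F
Why: Silyl ether formation with a silyl triflate, the standard way to cap a hindered tertiary alcohol; the stereocentre is untouched and the ether keeps this oxygen from being lost in step 2.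

**Step 2**
Reactants: 2 triethyl{[(1S)-4-methyl-1-(propan-2-yl)cyclohex-3-en-1-yl]oxy}silane
Product: 4 (5R)-2-methyl-5-(propan-2-yl)-5-[(triethylsilyl)oxy]cyclopent-1-ene-1-carbaldehyde, via keto-aldehyde 3 (not isolated)
Conditions: O3, CH2Cl2, −78 °C; Me2S, −78 → 23 °C; then piperidine, AcOH (0.2 equiv each), 40 °C
Reagents that add atoms: ozone [O-][O+]=O
Why: Ozonolysis followed by intramolecular aldol condensation (the known ring contraction of p-menthene keto-aldehydes): the aldehyde enamine adds to the methyl ketone (5-enolexo) and the new tertiary hydroxyl is lost as water, while the silyl ether is not a leaving group under enamine catalysis; the existing stereocentre is kept.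

**Step 3**
Reactants: 4 (5R)-2-methyl-5-(propan-2-yl)-5-[(triethylsilyl)oxy]cyclopent-1-ene-1-carbaldehyde; 5 4-(trimethylsilyl)but-3-yn-2-one
Product: 6 (5S)-5-hydroxy-5-[Cp]-1-(trimethylsilyl)pent-1-yn-3-one
Conditions: (+)-Ipc2BCl, Et3N, 5, Et2O, −78 → 0 °C; then 4, −78 → −20 °C; H2O2, pH 7 buffer, MeOH
Reagents that add atoms: none
Why: Paterson boron aldol of a methyl ketone: the chiral enol borinate is expected to attack the Si face of the aldehyde and so set the carbinol S (the reagent antipode fixes this sense and is swapped if it proves reversed).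

**Step 4**
Reactants: 6 (5S)-5-hydroxy-5-[Cp]-1-(trimethylsilyl)pent-1-yn-3-one
Product: 8 (1S,3R)-3-methyl-1-[Cp]pent-4-yne-1,3-diol, via C-silyl alkynediol 7 (not isolated)
Conditions: MeMgBr (3.5 equiv), CH2Cl2/Et2O, −78 °C; then MeOH, K2CO3, 23 °C
Reagents that add atoms: methylmagnesium bromide C[Mg]Br
Why: Chelation-controlled Grignard 1,2-addition (Cram–Reetz six-membered magnesium chelate, axial attack anti to the cyclopentenyl group) sets the tertiary carbinol R, and K2CO3/MeOH then removes the alkynyl silyl group.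

**Step 5**
Reactants: 8 (1S,3R)-3-methyl-1-[Cp]pent-4-yne-1,3-diol
Product: 10 (3R,6R,8aR)-6-hydroxy-6,8a-dimethyl-3-(propan-2-yl)-3-[(triethylsilyl)oxy]-1,2,3,5,6,8a-hexahydroazulen-7(8H)-one, via 2-methylideneoxolane 9 (not isolated)
Conditions: AuCl (5 mol %), K2CO3 (10 mol %), PhMe, 23 °C; then 170 °C (sealed tube, microwave)
Reagents that add atoms: none
Why: Tandem 5-exo-dig hydroalkoxylation/Claisen rearrangement (Ovaska-type ring expansion): the secondary hydroxyl closes the oxolane 9 (its enol ether cannot move into the ring because the neighbouring carbon is quaternary), and the [3,3] shift then closes the seven-membered carbocycle by forming C8–C8a on the face from which the C–O bond leaves, so the S carbinol that is destroyed dictates R at the quaternary C8a and the ring forces the cis C3a=C4 geometry; the step is an isomerisation.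

**Step 6**
Reactants: 10 (3R,6R,8aR)-6-hydroxy-6,8a-dimethyl-3-(propan-2-yl)-3-[(triethylsilyl)oxy]-1,2,3,5,6,8a-hexahydroazulen-7(8H)-one
Product: 11 (3R,6R,8aR)-6-hydroxy-6,8a-dimethyl-3-(propan-2-yl)-3-[(triethylsilyl)oxy]-1,2,3,5,6,8a-hexahydroazulen-7-yl trifluoromethanesulfonate
Conditions: KHMDS (2.2 equiv), PhNTf2, THF, −78 → 0 °C
Reagents that add atoms: N-phenylbis(trifluoromethanesulfonimide) O=S(=O)(N(c1ccccc1)S(=O)(=O)C(F)(F)F)C(F)(F)F
Why: Enol triflate formation: only C8 carries α-hydrogens, so one enolate forms and is sulfonylated on oxygen, while the hindered tertiary alkoxide is not; no stereocentre is affected.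

**Step 7**
Reactants: 11 (3R,6R,8aR)-6-hydroxy-6,8a-dimethyl-3-(propan-2-yl)-3-[(triethylsilyl)oxy]-1,2,3,5,6,8a-hexahydroazulen-7-yl trifluoromethanesulfonate
Product: 12 (3R,3aS,4S,6R,8aR)-4,6-dihydroxy-6,8a-dimethyl-3-(propan-2-yl)-3-[(triethylsilyl)oxy]-1,2,3,3a,4,5,6,8a-octahydroazulen-7-yl trifluoromethanesulfonate
Conditions: BH3·THF (4 equiv), THF, 0 → 23 °C; then H2O2, aq NaOAc, 0 °C
Reagents that add atoms: hydrogen peroxide OO
Why: Hydroboration–oxidation: boron adds to the less substituted C4 and hydrogen to C3a, syn, from the face opposite the angular methyl and the C3 silyloxy group (the α C6–O–BH2 borinate lies on the reacting face), which sets 3aS and 4S and gives the trans ring fusion; the electron-poor vinyl triflate is left alone.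

**Step 8**
Reactants: 12 (3R,3aS,4S,6R,8aR)-4,6-dihydroxy-6,8a-dimethyl-3-(propan-2-yl)-3-[(triethylsilyl)oxy]-1,2,3,3a,4,5,6,8a-octahydroazulen-7-yl trifluoromethanesulfonate
Product: 13 (3R,3aS,4S,6R,8aR)-6,8a-dimethyl-3-(propan-2-yl)-3-[(triethylsilyl)oxy]-1,2,3,3a,4,5,6,8a-octahydroazulene-4,6-diol
Conditions: Pd(OAc)2 (5 mol %), PPh3, Et3N, HCO2H, DMF, 60 °C
Reagents that add atoms: none
Why: Palladium-catalysed formate reduction of an enol triflate (Cacchi) gives the cis C7=C8 alkene; free hydroxyls and the silyl ether are tolerated and no stereocentre is touched.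

**Step 9**
Reactants: 13 (3R,3aS,4S,6R,8aR)-6,8a-dimethyl-3-(propan-2-yl)-3-[(triethylsilyl)oxy]-1,2,3,3a,4,5,6,8a-octahydroazulene-4,6-diol; 14 4-acetoxybenzoic acid
Product: 15 (3R,3aS,4S,6R,8aR)-6-hydroxy-6,8a-dimethyl-3-(propan-2-yl)-3-[(triethylsilyl)oxy]-1,2,3,3a,4,5,6,8a-octahydroazulen-4-yl 4-(acetyloxy)benzoate
Conditions: 14, EDC·HCl, DMAP, CH2Cl2, 23 °C
Reagents that add atoms: none
Why: Steglich esterification: only the secondary C4 hydroxyl is acylated (the tertiary allylic hydroxyl and the silylated tertiary oxygen are inert), with retention at C4.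

**Step 10**
Reactants: 15 (3R,3aS,4S,6R,8aR)-6-hydroxy-6,8a-dimethyl-3-(propan-2-yl)-3-[(triethylsilyl)oxy]-1,2,3,3a,4,5,6,8a-octahydroazulen-4-yl 4-(acetyloxy)benzoate
Product: 16 (3R,3aS,4S,6R,8aR)-3,6-dihydroxy-6,8a-dimethyl-3-(propan-2-yl)-1,2,3,3a,4,5,6,8a-octahydroazulen-4-yl 4-hydroxybenzoate (CNP0280165.4)
Conditions: TBAF·3H2O, THF, 0 → 23 °C
Reagents that add atoms: none
Why: Fluoride desilylation of the tertiary silyl ether together with cleavage of the phenolic acetate by the basic fluoride medium; the hindered, electron-rich p-oxidobenzoate ester and all stereocentres survive.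

**Compound list**
1 | (S)-(+)-terpinen-4-ol, (1S)-4-methyl-1-(propan-2-yl)cyclohex-3-en-1-ol | CC(C)[C@]1(O)CCC(C)=CC1 | starting material
2 | triethyl{[(1S)-4-methyl-1-(propan-2-yl)cyclohex-3-en-1-yl]oxy}silane | CC(C)[C@]1(O[Si](CC)(CC)CC)CCC(C)=CC1 | intermediate
3 | (3S)-6-oxo-3-(propan-2-yl)-3-[(triethylsilyl)oxy]heptanal (keto-aldehyde, not isolated) | CC(C)[C@@](O[Si](CC)(CC)CC)(CC=O)CCC(C)=O | intermediate
4 | (5R)-2-methyl-5-(propan-2-yl)-5-[(triethylsilyl)oxy]cyclopent-1-ene-1-carbaldehyde | CC(C)[C@]1(O[Si](CC)(CC)CC)CCC(C)=C1C=O | intermediate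
5 | 4-(trimethylsilyl)but-3-yn-2-one | CC(=O)C#C[Si](C)(C)C | starting material
6 | (5S)-5-hydroxy-5-[Cp]-1-(trimethylsilyl)pent-1-yn-3-one | CC(C)[C@]1(O[Si](CC)(CC)CC)CCC(C)=C1[C@@H](O)CC(=O)C#C[Si](C)(C)C | intermediate
7 | (1S,3R)-3-methyl-1-[Cp]-5-(trimethylsilyl)pent-4-yne-1,3-diol (not isolated) | CC(C)[C@]1(O[Si](CC)(CC)CC)CCC(C)=C1[C@@H](O)C[C@@](C)(O)C#C[Si](C)(C)C | intermediate
8 | (1S,3R)-3-methyl-1-[Cp]pent-4-yne-1,3-diol | CC(C)[C@]1(O[Si](CC)(CC)CC)CCC(C)=C1[C@@H](O)C[C@@](C)(O)C#C | intermediate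
9 | (3R,5S)-3-methyl-2-methylidene-5-[Cp]oxolan-3-ol (not isolated) | CC(C)[C@]1(O[Si](CC)(CC)CC)CCC(C)=C1[C@@H]1C[C@@](C)(O)C(=C)O1 | intermediate
10 | (3R,6R,8aR)-6-hydroxy-6,8a-dimethyl-3-(propan-2-yl)-3-[(triethylsilyl)oxy]-1,2,3,5,6,8a-hexahydroazulen-7(8H)-one | CC(C)[C@]1(O[Si](CC)(CC)CC)CC[C@]2(C)CC(=O)[C@](C)(O)CC=C12 | intermediate
11 | (3R,6R,8aR)-6-hydroxy-6,8a-dimethyl-3-(propan-2-yl)-3-[(triethylsilyl)oxy]-1,2,3,5,6,8a-hexahydroazulen-7-yl trifluoromethanesulfonate | CC(C)[C@]1(O[Si](CC)(CC)CC)CC[C@]2(C)C=C(OS(=O)(=O)C(F)(F)F)[C@](C)(O)CC=C12 | intermediate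
12 | (3R,3aS,4S,6R,8aR)-4,6-dihydroxy-6,8a-dimethyl-3-(propan-2-yl)-3-[(triethylsilyl)oxy]-1,2,3,3a,4,5,6,8a-octahydroazulen-7-yl trifluoromethanesulfonate | CC(C)[C@]1(O[Si](CC)(CC)CC)CC[C@]2(C)C=C(OS(=O)(=O)C(F)(F)F)[C@](C)(O)C[C@H](O)[C@H]21 | intermediate
13 | (3R,3aS,4S,6R,8aR)-6,8a-dimethyl-3-(propan-2-yl)-3-[(triethylsilyl)oxy]-1,2,3,3a,4,5,6,8a-octahydroazulene-4,6-diol | CC(C)[C@]1(O[Si](CC)(CC)CC)CC[C@]2(C)C=C[C@](C)(O)C[C@H](O)[C@H]21 | intermediate
14 | 4-acetoxybenzoic acid | CC(=O)Oc1ccc(cc1)C(=O)O | starting material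
15 | (3R,3aS,4S,6R,8aR)-6-hydroxy-6,8a-dimethyl-3-(propan-2-yl)-3-[(triethylsilyl)oxy]-1,2,3,3a,4,5,6,8a-octahydroazulen-4-yl 4-(acetyloxy)benzoate | CC(C)[C@]1(O[Si](CC)(CC)CC)CC[C@]2(C)C=C[C@](C)(O)C[C@H](OC(=O)c3ccc(OC(C)=O)cc3)[C@H]21 | intermediate
16 | (3R,3aS,4S,6R,8aR)-3,6-dihydroxy-6,8a-dimethyl-3-(propan-2-yl)-1,2,3,3a,4,5,6,8a-octahydroazulen-4-yl 4-hydroxybenzoate | CC(C)[C@]1(O)CC[C@]2(C)C=C[C@](C)(O)C[C@H](OC(=O)c3ccc(O)cc3)[C@H]21 | target

**Totals**
Total step count: 10. Longest linear sequence: 10.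

**Steps most likely to fail, with fallbacks**

Step 5. The Claisen shift has to form a quaternary centre at a tetrasubstituted, crowded cyclopentene carbon, and the oxolane oxygen sits on the same face as the isopropyl group, so the thermal reaction may need temperatures at which 9 decomposes. The fallback sets out from 8. The gold-catalysed closure is run alone at 23 °C and oxolane 9 is isolated over basic alumina. Enol ether 9 is then rearranged at low temperature with i-Bu3Al (CH2Cl2, −78 → 23 °C), a Lewis-acid-promoted Claisen in which the aluminium reduces the ketone as it forms. This gives (3R,6R,8aR)-6,8a-dimethyl-3-(propan-2-yl)-3-[(triethylsilyl)oxy]-1,2,3,5,6,7,8,8a-octahydroazulene-6,7-diol F3 as C7 epimers. Dess–Martin oxidation of the secondary hydroxyl returns to 10.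

Step 3. The aldehyde is flanked by a tetrasubstituted alkene and a quaternary centre, so the boron aldol may be slow or weakly selective. The fallback sets out from 4. A catalytic enantioselective Mukaiyama acetate aldol with the trimethylsilyl ketene acetal of S-tert-butyl thioacetate (Carreira-type Ti(IV) catalyst, the enantiomer giving Si-face attack) gives S-tert-butyl (3S)-3-hydroxy-3-[Cp]propanethioate F1. Treatment with MeNHOMe·HCl and i-PrMgCl gives (3S)-3-hydroxy-N-methoxy-N-methyl-3-[Cp]propanamide F2. Lithium (trimethylsilyl)acetylide (2.2 equiv) adds once to the amide and the route is rejoined at 6.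

Step 7. Both alkene faces are hindered, and the wrong face would give the cis-fused C3a/C4 epimers. The fallback sets out from 11 and delivers silicon and hydrogen from the α-oriented C6 oxygen through a tether. Silylation of the tertiary hydroxyl with chlorodimethylsilane and Et3N gives the dimethylsilyl ether of 11 F4. Karstedt platinum(0) then effects intramolecular 5-exo hydrosilylation of C3a=C4 to the 4,6-O–SiMe2-bridged siloxane F5, with Si at C4 and H at C3a both on the α-face. Tamao–Fleming oxidation (H2O2, KF, KHCO3) replaces silicon by hydroxyl with retention and comes back to the route at 12.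

**Further compounds**
F1 | step 3 | S-tert-butyl (3S)-3-hydroxy-3-[(5R)-2-methyl-5-(propan-2-yl)-5-[(triethylsilyl)oxy]cyclopent-1-en-1-yl]propanethioate | CC(C)[C@]1(O[Si](CC)(CC)CC)CCC(C)=C1[C@@H](O)CC(=O)SC(C)(C)C
F2 | step 3 | (3S)-3-hydroxy-N-methoxy-N-methyl-3-[(5R)-2-methyl-5-(propan-2-yl)-5-[(triethylsilyl)oxy]cyclopent-1-en-1-yl]propanamide | CC(C)[C@]1(O[Si](CC)(CC)CC)CCC(C)=C1[C@@H](O)CC(=O)N(C)OC
F3 | step 5 | (3R,6R,8aR)-6,8a-dimethyl-3-(propan-2-yl)-3-[(triethylsilyl)oxy]-1,2,3,5,6,7,8,8a-octahydroazulene-6,7-diol (C7 epimers) | CC(C)[C@]1(O[Si](CC)(CC)CC)CC[C@]2(C)CC(O)[C@](C)(O)CC=C12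
F4 | step 7 | (3R,6R,8aR)-6-[(dimethylsilyl)oxy]-6,8a-dimethyl-3-(propan-2-yl)-3-[(triethylsilyl)oxy]-1,2,3,5,6,8a-hexahydroazulen-7-yl trifluoromethanesulfonate | CC(C)[C@]1(O[Si](CC)(CC)CC)CC[C@]2(C)C=C(OS(=O)(=O)C(F)(F)F)[C@](C)(O[SiH](C)C)CC=C12
F5 | step 7 | 4,6-O–SiMe2-bridged siloxane of 12 (C4–Si and C6–O–Si in a 1-oxa-2-silacyclopentane; 3R,3aR,4S,6R,8aR; H at C3a and Si at C4 both α) | CC(C)[C@]1(O[Si](CC)(CC)CC)CC[C@]2(C)C=C(OS(=O)(=O)C(F)(F)F)[C@@]3(C)C[C@@H]([C@H]21)[Si](C)(C)O3
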